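What does more free catalyst buy at the moment when half of the substrate is gone?

* factor on the rate of making product when 50% of the substrate are converted if free catalyst is charged twice over
* factor on the rate when 50% of the substrate are converted if free catalyst is charged at 80 mM instead

| setting | cedar | ash | birch | flask |
|---|---|---|---|---|
| substrate | 0.23 M | 0.34 M | 0.45 M | 0.45 M |
| free catalyst | 14 mM | 14 mM | 21 mM | 14 mM |
| remark | run made earlier | run made earlier | run made earlier |  |

| run | time / min | product / % | substrate / % |
|---|---|---|---|
| cedar | 0.250 | 7.9 | 89.4 |
| cedar | 0.417 | 13.1 | 84.1 |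
| cedar | 0.667 | 21.6 | 74.8 |
| cedar | 0.833 | 26.5 | 71.2 |
| cedar | 1.33 | 41.8 | 57.2 |
| cedar | 2.00 | 56.1 | 42.6 |
| cedar | 3.00 | 72.7 | 27.0 |
| ash | 0.500 | 13.3 | 84.1 |
| ash | 1.00 | 27.3 | 70.7 |
| ash | 1.33 | 35.0 | 62.2 |
| ash | 2.00 | 49.4 | 48.6 |
| ash | 2.50 | 58.3 | 39.4 |
| ash | 3.00 | 65.1 | 33.1 |
| birch | 0.250 | 6.7 | 89.6 |
| birch | 0.500 | 16.8 | 80.5 |
| birch | 0.833 | 28.5 | 68.1 |
| birch | 1.50 | 47.5 | 49.2 |
| birch | 3.00 | 79.0 | 20.1 |

(scatter of a reading: 0.5 percentage points)

- on the list of suspects stand: substrate + free catalyst -> catalyst intermediate A; catalyst intermediate A -> catalyst intermediate B; catalyst intermediate B -> free catalyst + product; free catalyst -> spent catalyst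

The first step is to compare two runs at one substrate concentration. Ash between 0.500 min and 1.00 min and birch between 0.833 min and 1.50 min both pass about 0.263 M substrate, and product per catalyst charged reads 6.80 min⁻¹ in ash and 6.10 min⁻¹ in birch. That is near enough for this reckoning to take the rate as first order in the free catalyst charged.

On that assumption, and at one substrate charge, this reckoning lets the fraction left follow a single clock: the catalyst-time τ, free catalyst charged multiplied by time. Birch shares the flask's charge of 0.45 M, whereas cedar and ash do not: at 3.00 min cedar has less substrate left than ash, 27.0% against 33.1%. The birch row at 1.50 min has 49.2% substrate left, so τ = 31.5 mM·min for that fraction left. The flask, at 14 mM, is reckoned to need 2.25 min to reach the same τ. With the substrate charge held at 0.45 M, equal fraction left means equal substrate, so in this reckoning the rate follows the catalyst charge: it gives 2 and 5.71.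

The forecast says 2.03 and 6; its second factor is higher than this reckoning's, on the ground “so product rate reflects slightly earlier, higher substrate”.

The simulation gives 2.14 and 6.54, and the flask reaches 50% conversion at 2.26 min.

substrate + free catalyst → catalyst intermediate A (k = 0.878 L mol⁻¹ s⁻¹); catalyst intermediate A → catalyst intermediate B (k = 0.449 s⁻¹); catalyst intermediate B → free catalyst + product (k = 0.422 s⁻¹); free catalyst → spent catalyst (k = 0.00189 s⁻¹) In the flask, spent catalyst stands at 1.80% of the catalyst charged at 0.400 min and at 9.29% at 2.00 min. At 80 mM, the same τ comes at 0.394 min, and the simulated factor stands at 1.14 times the ratio of the charges.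

(Readings and results were computed with constants of no real substance; noise was put on by code.)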